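**Plan**
- Retrosynthesis: the C9 ketone is taken back to a silyl-protected carbinol; then the C12–C13 bond (ring carbinol carbon to the octenyl CH2) is cut, then C7=C8 (aldol condensation), then C5=C6 (cross-metathesis). The ring goes back to a 4-silyloxycyclopentenone.
- Forward: (S)-4-silyloxycyclopentenone is chlorinated at C10 and its carbonyl is moved from C9 to C12 (Luche reduction, TBDPS on, TBS off, oxidation). The C1–C7 enal is condensed onto C8, the (Z)-oct-2-enyl group is added to the C12 ketone, and C9 is desilylated and oxidised last.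
- Enabling feature: in the cyclopentene ring C9 and C12 are the two oxygen-bearing carbons, 1,3 to each other across C8, and all other ring atoms are sp2. An sp3 silyloxy centre at C9 is therefore the only marker that distinguishes the two faces of a C12 ketone, and it vanishes when C9 becomes the ketone of the target.
- Stereochemistry: 12R comes from addition anti to the (9R)-silyl ether, which in turn comes from the (S) centre of the starting enone through a cis-selective Luche reduction. 7Z arises because the aldol condensation is run on the C12 ketone (chain anti to C12=O, syn to C9). 14Z is carried in from (Z)-oct-2-en-1-ol and 5E comes from the metathesis.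

Key step: step 10

Assumption: positions are numbered as in a prostanoid (ester carbon C1, ring C8–C12, allylic CH2 = C13), and compounds 1, 8, 9 and 15 are taken as commercial.

**Step 1**
Reactants: 1 (S)-4-[(tert-butyldimethylsilyl)oxy]cyclopent-2-en-1-one
Product: 3 (S)-4-[(tert-butyldimethylsilyl)oxy]-2-chlorocyclopent-2-en-1-one, via dichloride adduct 2 (not isolated)
Conditions: PhICl2, pyridine, CH2Cl2, 0 °C to rt
Reagents that add atoms: iodobenzene dichloride, ClI(Cl)c1ccccc1
Why: Chlorine adds across the enone C=C and pyridine removes the acidic α-proton with loss of the β-chloride (addition–dehydrochlorination, the usual α-halogenation of a cyclic enone), which leaves chlorine on the α-carbon (C10) only and does not touch the silyloxy stereocentre.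

**Step 2**
Reactants: 3 (S)-4-[(tert-butyldimethylsilyl)oxy]-2-chlorocyclopent-2-en-1-one
Product: 4 (1R,4S)-4-[(tert-butyldimethylsilyl)oxy]-2-chlorocyclopent-2-en-1-ol (cis)
Conditions: NaBH4, CeCl3·7H2O, MeOH, −78 °C
Reagents that add atoms: none
Why: Luche 1,2-reduction should deliver hydride to the C9 carbonyl from the face opposite the C12 silyloxy group, so the new C9 carbinol is cis to it (1R); the trans isomer is a diastereomer and is removed here by chromatography.

**Step 3**
Reactants: 4 (1R,4S)-4-[(tert-butyldimethylsilyl)oxy]-2-chlorocyclopent-2-en-1-ol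
Product: 5 (3S,5R)-3-[(tert-butyldimethylsilyl)oxy]-5-[(tert-butyldiphenylsilyl)oxy]-1-chlorocyclopent-1-ene (cis)
Conditions: TBDPSCl, imidazole, DMAP (cat.), DMF, rt
Reagents that add atoms: tert-butyl(chloro)diphenylsilane, CC(C)(C)[Si](Cl)(c1ccccc1)c1ccccc1
Why: Imidazole-promoted silylation of the secondary alcohol installs a bulky, non-chelating group at C9 that outlasts TBS removal and later directs the key addition.

**Step 4**
Reactants: 5 (3S,5R)-3-[(tert-butyldimethylsilyl)oxy]-5-[(tert-butyldiphenylsilyl)oxy]-1-chlorocyclopent-1-ene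
Product: 6 (1S,4R)-4-[(tert-butyldiphenylsilyl)oxy]-3-chlorocyclopent-2-en-1-ol (cis)
Conditions: PPTS, MeOH, rt to 40 °C
Reagents that add atoms: none
Why: Acid-catalysed methanolysis cleaves a secondary TBS ether much faster than a TBDPS ether (selective desilylation), so only the C12 hydroxyl should be freed.

**Step 5**
Reactants: 6 (1S,4R)-4-[(tert-butyldiphenylsilyl)oxy]-3-chlorocyclopent-2-en-1-ol
Product: 7 (R)-4-[(tert-butyldiphenylsilyl)oxy]-3-chlorocyclopent-2-en-1-one
Conditions: Dess–Martin periodinane, pyridine, CH2Cl2, 0 °C to rt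
Reagents that add atoms: none
Why: Dess–Martin oxidation of the allylic alcohol gives the C12 enone under buffered, non-epimerising conditions; the old C12 centre is erased and C9 now carries all the stereochemical information.

**Step 6**
Reactants: 8 methyl hex-5-enoate; 9 (E)-but-2-enal
Product: 10 methyl (5E)-7-oxohept-5-enoate
Conditions: Ru–NHC 2-isopropoxybenzylidene metathesis catalyst (2nd generation, 3 mol %), excess 9, CH2Cl2, 40 °C
Reagents that add atoms: none
Why: Olefin cross-metathesis of a terminal alkene with crotonaldehyde should give the E enal with loss of propene.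

**Step 7**
Reactants: 7 (R)-4-[(tert-butyldiphenylsilyl)oxy]-3-chlorocyclopent-2-en-1-one; 10 methyl (5E)-7-oxohept-5-enoate
Product: 12 methyl (5E)-7-[(1R,2R)-2-[(tert-butyldiphenylsilyl)oxy]-3-chloro-5-oxocyclopent-3-en-1-yl]-7-hydroxyhept-5-enoate (C7 epimers), via lithium enolate 11 (not isolated)
Conditions: LiHMDS, THF, −78 °C; then 10, −78 °C; AcOH quench at −78 °C
Reagents that add atoms: none
Why: Kinetic deprotonation at the only α′ position (C8) gives the cross-conjugated lithium enolate, which adds 1,2 to the enal at −78 °C (directed aldol addition, as known for 4-silyloxycyclopent-2-enones); the new centres at C7 and C8 are removed in the next step, so their configuration does not matter.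

**Step 8**
Reactants: 12 methyl (5E)-7-[(1R,2R)-2-[(tert-butyldiphenylsilyl)oxy]-3-chloro-5-oxocyclopent-3-en-1-yl]-7-hydroxyhept-5-enoate
Product: 14 methyl (5E,7E)-7-[(2R)-2-[(tert-butyldiphenylsilyl)oxy]-3-chloro-5-oxocyclopent-3-en-1-ylidene]hept-5-enoate, via allylic mesylate 13 (not isolated)
Conditions: MsCl, Et3N (excess), CH2Cl2, −20 °C to rt
Reagents that add atoms: none
Why: Mesylation and E1cB elimination (aldol condensation by dehydration of a β-hydroxy ketone) should give the thermodynamically preferred enone in which the dienyl chain points away from the C12 carbonyl and towards C9, which is the arrangement named 7Z once C9 is the ketone.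

**Step 9**
Reactants: 15 (Z)-oct-2-en-1-ol
Product: 18 tributyl[(2Z)-oct-2-en-1-yl]stannane, via lithium alkoxide 16 (not isolated), via allylic mesylate 17 (not isolated)
Conditions: n-BuLi, THF, −78 °C; MsCl, −78 °C; then Bu3SnLi (from Bu3SnH and LDA, THF, 0 °C), −78 °C
Reagents that add atoms: tributylstannyllithium, [Li][Sn](CCCC)(CCCC)CCCC (made in the flask from tributyltin hydride, CCCC[SnH](CCCC)CCCC, and LDA)
Why: One-pot mesylation of the primary allylic alkoxide and SN2 displacement by the stannyl anion (allylstannane synthesis from allylic alcohols) should occur at the primary carbon without allylic shift and keep the Z alkene.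

**Step 10**
Reactants: 14 methyl (5E,7E)-7-[(2R)-2-[(tert-butyldiphenylsilyl)oxy]-3-chloro-5-oxocyclopent-3-en-1-ylidene]hept-5-enoate; 18 tributyl[(2Z)-oct-2-en-1-yl]stannane
Product: 21 methyl (5E,7E)-7-[(2R,5R)-5-[(tert-butyldiphenylsilyl)oxy]-4-chloro-2-hydroxy-2-[(2Z)-oct-2-en-1-yl]cyclopent-3-en-1-ylidene]hept-5-enoate, via (Z)-oct-2-enyllithium 19 (not isolated), via (Z)-oct-2-enylcerium dichloride 20 (not isolated)
Conditions: 18, n-BuLi, THF, −78 °C; anhydrous CeCl3 (THF slurry), −78 °C; then 14, THF, −78 °C; aq NH4Cl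
Reagents that add atoms: none
Why: Tin–lithium exchange on 18 gives the (Z)-oct-2-enyl anion 19 in its favoured endo (Z) form, and transmetalation at −78 °C gives the η1-allylcerium 20 bound at the unsubstituted terminus, which transfers that carbon to the C12 carbonyl carbon of 14 in a direct 1,2-addition without allylic shift. The closest known reaction type is the addition of allylcerium reagents, made from allyllithiums and CeCl3, to α,β-unsaturated carbonyl compounds, which goes 1,2, through the less substituted allyl terminus and with retention of a Z double bond at −78 °C. No ring is closed. The new C12 stereocentre is controlled by the C9 OTBDPS group: C9 is the only sp3 atom of the ring and lies 1,3 to C12 across C8, so its silyloxy group covers one face of the flat dienone and the octenyl group should enter from the other (C12–OH cis to C9–OSi, 9R gives 12R). The step needs α over γ attack, Z retention, 1,2 over 1,4/1,6 addition (C10 carries a displaceable chloride, C7 and C5 are vinylogous acceptor positions) and ketone over ester selectivity; the oxophilic, weakly basic cerium reagent, the hindered ketone and the low temperature should secure these, and the non-chelating silyl ether avoids syn delivery. Any C12 epimer is a diastereomer at this stage and is removed before C9 is oxidised.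

**Step 11**
Reactants: 21 methyl (5E,7E)-7-[(2R,5R)-5-[(tert-butyldiphenylsilyl)oxy]-4-chloro-2-hydroxy-2-[(2Z)-oct-2-en-1-yl]cyclopent-3-en-1-ylidene]hept-5-enoate
Product: 22 methyl (5E,7E)-7-[(2R,5R)-4-chloro-2,5-dihydroxy-2-[(2Z)-oct-2-en-1-yl]cyclopent-3-en-1-ylidene]hept-5-enoate
Conditions: TBAF, AcOH (1:1), THF, 0 °C to rt
Reagents that add atoms: none
Why: Fluoride-mediated cleavage of the silyl ether, buffered with acetic acid to spare the methyl ester and the bis-allylic alcohols, should free the C9 hydroxyl; no enone is present at this stage, so the triene is not open to conjugate addition.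

**Step 12**
Reactants: 22 methyl (5E,7E)-7-[(2R,5R)-4-chloro-2,5-dihydroxy-2-[(2Z)-oct-2-en-1-yl]cyclopent-3-en-1-ylidene]hept-5-enoate
Product: 23 chlorovulone III, methyl (5E,7Z)-7-[(2R)-4-chloro-2-hydroxy-2-[(2Z)-oct-2-en-1-yl]-5-oxocyclopent-3-en-1-ylidene]hept-5-enoate
Conditions: Dess–Martin periodinane, pyridine, CH2Cl2, 0 °C, dark
Reagents that add atoms: none
Why: Dess–Martin oxidation should convert the secondary, doubly allylic C9 alcohol into the ketone while the tertiary C12 alcohol cannot be oxidised; this removes the temporary C9 stereocentre and unveils the cross-conjugated chlorodienone with 12R and 7Z already in place.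

**Compound list**
1 | (S)-4-[(tert-butyldimethylsilyl)oxy]cyclopent-2-en-1-one | CC(C)(C)[Si](C)(C)O[C@@H]1C=CC(=O)C1 | starting material
2 | (4S)-4-[(tert-butyldimethylsilyl)oxy]-2,3-dichlorocyclopentan-1-one (C2/C3 isomers) | CC(C)(C)[Si](C)(C)O[C@@H]1C(Cl)C(Cl)C(=O)C1 | intermediate
3 | (S)-4-[(tert-butyldimethylsilyl)oxy]-2-chlorocyclopent-2-en-1-one | CC(C)(C)[Si](C)(C)O[C@@H]1C=C(Cl)C(=O)C1 | intermediate
4 | (1R,4S)-4-[(tert-butyldimethylsilyl)oxy]-2-chlorocyclopent-2-en-1-ol | CC(C)(C)[Si](C)(C)O[C@@H]1C=C(Cl)[C@H](O)C1 | intermediate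
5 | (3S,5R)-3-[(tert-butyldimethylsilyl)oxy]-5-[(tert-butyldiphenylsilyl)oxy]-1-chlorocyclopent-1-ene | CC(C)(C)[Si](C)(C)O[C@@H]1C=C(Cl)[C@H](O[Si](c2ccccc2)(c2ccccc2)C(C)(C)C)C1 | intermediate
6 | (1S,4R)-4-[(tert-butyldiphenylsilyl)oxy]-3-chlorocyclopent-2-en-1-ol | O[C@@H]1C=C(Cl)[C@H](O[Si](c2ccccc2)(c2ccccc2)C(C)(C)C)C1 | intermediate
7 | (R)-4-[(tert-butyldiphenylsilyl)oxy]-3-chlorocyclopent-2-en-1-one | O=C1C=C(Cl)[C@H](O[Si](c2ccccc2)(c2ccccc2)C(C)(C)C)C1 | intermediate
8 | methyl hex-5-enoate | COC(=O)CCCC=C | starting material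
9 | (E)-but-2-enal | C/C=C/C=O | starting material
10 | methyl (5E)-7-oxohept-5-enoate | COC(=O)CCC/C=C/C=O | intermediate
11 | lithium enolate of 7, lithium (5R)-5-[(tert-butyldiphenylsilyl)oxy]-4-chlorocyclopenta-1,3-dien-2-olate | [Li]OC1=C[C@@H](O[Si](c2ccccc2)(c2ccccc2)C(C)(C)C)C(Cl)=C1 | intermediate
12 | methyl (5E)-7-[(1R,2R)-2-[(tert-butyldiphenylsilyl)oxy]-3-chloro-5-oxocyclopent-3-en-1-yl]-7-hydroxyhept-5-enoate (C7 epimers) | O=C1C=C(Cl)[C@H](O[Si](c2ccccc2)(c2ccccc2)C(C)(C)C)[C@H]1C(O)/C=C/CCCC(=O)OC | intermediate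
13 | 7-O-methanesulfonate of 12 | O=C1C=C(Cl)[C@H](O[Si](c2ccccc2)(c2ccccc2)C(C)(C)C)[C@H]1C(OS(C)(=O)=O)/C=C/CCCC(=O)OC | intermediate
14 | methyl (5E,7E)-7-[(2R)-2-[(tert-butyldiphenylsilyl)oxy]-3-chloro-5-oxocyclopent-3-en-1-ylidene]hept-5-enoate | O=C1C=C(Cl)[C@H](O[Si](c2ccccc2)(c2ccccc2)C(C)(C)C)/C1=C\C=C\CCCC(=O)OC | intermediate
15 | (Z)-oct-2-en-1-ol | CCCCC/C=C\CO | starting material
16 | lithium (Z)-oct-2-en-1-olate | CCCCC/C=C\CO[Li] | intermediate
17 | (Z)-oct-2-en-1-yl methanesulfonate | CCCCC/C=C\COS(C)(=O)=O | intermediate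
18 | tributyl[(2Z)-oct-2-en-1-yl]stannane | CCCCC/C=C\C[Sn](CCCC)(CCCC)CCCC | intermediate
19 | (Z)-oct-2-en-1-yllithium | [Li]C/C=C\CCCCC | intermediate
20 | dichloro[(2Z)-oct-2-en-1-yl]cerium | Cl[Ce](Cl)C/C=C\CCCCC | intermediate
21 | methyl (5E,7E)-7-[(2R,5R)-5-[(tert-butyldiphenylsilyl)oxy]-4-chloro-2-hydroxy-2-[(2Z)-oct-2-en-1-yl]cyclopent-3-en-1-ylidene]hept-5-enoate | CCCCC/C=C\C[C@@]1(O)C=C(Cl)[C@H](O[Si](c2ccccc2)(c2ccccc2)C(C)(C)C)/C1=C\C=C\CCCC(=O)OC | intermediate
22 | methyl (5E,7E)-7-[(2R,5R)-4-chloro-2,5-dihydroxy-2-[(2Z)-oct-2-en-1-yl]cyclopent-3-en-1-ylidene]hept-5-enoate | CCCCC/C=C\C[C@@]1(O)C=C(Cl)[C@H](O)/C1=C\C=C\CCCC(=O)OC | intermediate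
23 | chlorovulone III, methyl (5E,7Z)-7-[(2R)-4-chloro-2-hydroxy-2-[(2Z)-oct-2-en-1-yl]-5-oxocyclopent-3-en-1-ylidene]hept-5-enoate | CCCCC/C=C\C[C@@]1(O)C=C(Cl)C(=O)/C1=C\C=C\CCCC(=O)OC | target

**Step count and risks**
Total steps: 12. Longest linear sequence: 10 steps (1 → 3 → 4 → 5 → 6 → 7 → 12 → 14 → 21 → 22 → 23).

Steps most likely to fail:

1. Step 10. The Z geometry may erode through E/Z equilibration of the allyl anion before or after transmetalation, attack may occur through the substituted allyl terminus, or the reagent may add in a conjugate sense with displacement of the C10 chloride. Fallback, setting out from 14: the unsubstituted allyl group, which has neither a regiochemical nor a geometric issue, is added as allylmagnesium bromide pre-mixed with CeCl3 at −78 °C to give methyl (5E,7E)-7-[(2R,5R)-5-[(tert-butyldiphenylsilyl)oxy]-4-chloro-2-hydroxy-2-(prop-2-en-1-yl)cyclopent-3-en-1-ylidene]hept-5-enoate F1. A Z-selective cross-metathesis of its terminal alkene with hept-1-ene (cyclometalated ruthenium Z-selective catalyst) then builds the C14=C15 bond, and the route is rejoined at 21.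

2. Step 7. The amide base may attack the β-chloro enone by addition–elimination, the enolate may lose silanolate, or the enal may be consumed by self-condensation. Fallback, setting out from 7: soft enolisation with TMSOTf/Et3N gives the silyloxydiene tert-butyl{[(1R)-2-chloro-4-[(trimethylsilyl)oxy]cyclopenta-2,4-dien-1-yl]oxy}diphenylsilane F2, which is combined with 10 in a BF3·OEt2-promoted Mukaiyama aldol addition at −78 °C. Aqueous work-up returns the route at 12.

3. Step 8. The elimination may give a mixture of C7=C8 geometries, or the allylic mesylate may ionise or be displaced with allylic shift before it eliminates. Fallback, setting out from 7: the lithium enolate is C-phosphinylated with diethyl chlorophosphite to give diethyl [(2R)-2-[(tert-butyldiphenylsilyl)oxy]-3-chloro-5-oxocyclopent-3-en-1-yl]phosphonite F3, which is oxidised in the same flask (air or t-BuOOH) to diethyl [(2R)-2-[(tert-butyldiphenylsilyl)oxy]-3-chloro-5-oxocyclopent-3-en-1-yl]phosphonate F4. A Horner–Wadsworth–Emmons reaction of F4 with 10 (LiCl, iPr2NEt, MeCN) then forms the E-configured exocyclic enone directly, and the route is rejoined at 14 without passing through 12 and 13.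

**Further compounds**
F1 | step 10 | methyl (5E,7E)-7-[(2R,5R)-5-[(tert-butyldiphenylsilyl)oxy]-4-chloro-2-hydroxy-2-(prop-2-en-1-yl)cyclopent-3-en-1-ylidene]hept-5-enoate | C=CC[C@@]1(O)C=C(Cl)[C@H](O[Si](c2ccccc2)(c2ccccc2)C(C)(C)C)/C1=C\C=C\CCCC(=O)OC
F2 | step 7 | tert-butyl{[(1R)-2-chloro-4-[(trimethylsilyl)oxy]cyclopenta-2,4-dien-1-yl]oxy}diphenylsilane | C[Si](C)(C)OC1=C[C@@H](O[Si](c2ccccc2)(c2ccccc2)C(C)(C)C)C(Cl)=C1
F3 | step 8 | diethyl [(2R)-2-[(tert-butyldiphenylsilyl)oxy]-3-chloro-5-oxocyclopent-3-en-1-yl]phosphonite (C1 epimers) | CCOP(OCC)C1[C@@H](O[Si](c2ccccc2)(c2ccccc2)C(C)(C)C)C(Cl)=CC1=O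
F4 | step 8 | diethyl [(2R)-2-[(tert-butyldiphenylsilyl)oxy]-3-chloro-5-oxocyclopent-3-en-1-yl]phosphonate (C1 epimers) | CCOP(=O)(OCC)C1[C@@H](O[Si](c2ccccc2)(c2ccccc2)C(C)(C)C)C(Cl)=CC1=O
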